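**Retrosynthetic overview**
1. Both exocyclic Z-alkenes are cut by Wittig disconnection, giving a C4 bis-phosphonium linchpin and two diastereomeric hydroxy ketones (the cis half and the trans half), joined one after the other.
2. Each cyclopentanol ring comes from one common keto aldehyde by carbonyl-ene closure: Me2AlCl for the cis half, a confined Brønsted acid for the trans half.
3. The oxane ring of that keto aldehyde is cut at O–C2: a catalytic asymmetric intramolecular oxa-Michael addition with face-selective protonation of an α-branched enal sets both acyclic-type stereocentres.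
4. The enal comes from cross-aldol condensation of 6-methylhept-5-enal with the ketolactol made from furfuryl alcohol (Achmatowicz rearrangement, hydrogenation).
5. Ring order: oxane ring first, cyclopentane ring second, union of the two halves last.

Assumption: the SMILES is taken literally, so the two halves are diastereomers (isopropenyl-bearing carbon R in one half, S in the other; all other centres identical) and two different halves must be joined; reagent 2 is bought as its commercial THF solution.

**Step 1**
Reactants: 1 1-bromo-3-methylbut-2-ene; 2 [2-(1,3-dioxolan-2-yl)ethyl]magnesium bromide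
Product: 4 6-methylhept-5-enal, via dioxolane acetal 3 (not isolated)
Conditions: Li2CuCl4 (3 mol %), THF, −20 to 0 °C; then 1 M HCl, THF, rt
Reagents that add atoms: water (O)
Why: Copper-catalysed Kochi-type cross-coupling of the Grignard reagent at the primary carbon of the prenyl bromide builds the chain, and mild acetal hydrolysis frees the aldehyde without touching the trisubstituted alkene; no stereocentre is formed.

**Step 2**
Reactants: 5 furan-2-ylmethanol
Product: 6 6-hydroxy-2H-pyran-3(6H)-one
Conditions: N-bromosuccinimide, NaHCO3, THF/H2O 4:1, 0 °C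
Reagents that add atoms: water (O)
Why: Achmatowicz oxidative rearrangement opens the furan to the cis-enedione, which recloses through the hydroxymethyl oxygen to the pyranone lactol (racemic anomeric centre, lost in step 4).

**Step 3**
Reactants: 6 6-hydroxy-2H-pyran-3(6H)-one
Product: 7 6-hydroxyoxan-3-one
Conditions: H2 (1 atm), Pd/C, EtOAc, rt
Reagents that add atoms: none
Why: Chemoselective heterogeneous hydrogenation of the enone C=C leaves ketone and lactol intact and gives the cyclic form of 5-hydroxy-4-oxopentanal.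

**Step 4**
Reactants: 4 6-methylhept-5-enal; 7 6-hydroxyoxan-3-one
Product: 8 (2E)-7-hydroxy-2-(4-methylpent-3-en-1-yl)-6-oxohept-2-enal
Conditions: pyrrolidine (20 mol %), PhCO2H (20 mol %), CH2Cl2, rt; 4 added slowly to 7 (3 equiv)
Reagents that add atoms: none
Why: Amine-catalysed cross-aldol condensation (enamine of 4 adds to the open aldehyde form of 7, then dehydration) gives the thermodynamically preferred E-2-alkyl-2-enal; slow addition of 4 to excess 7 holds back self-condensation, and the α-branched enal is a poor iminium partner for a secondary amine, so it does not cyclise here.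

**Step 5**
Reactants: 8 (2E)-7-hydroxy-2-(4-methylpent-3-en-1-yl)-6-oxohept-2-enal
Product: 9 (2R)-6-methyl-2-[(2R)-5-oxooxan-2-yl]hept-5-enal
Conditions: 9-amino-9-deoxy-epi-quinidine or 9-amino-9-deoxy-epi-quinine (20 mol %), 3,3′-bis(2,4,6-triisopropylphenyl)-1,1′-binaphthyl-2,2′-diyl hydrogen phosphate (40 mol %, one antipode), toluene, 0 °C (amine/acid pair matched by screening to give the drawn configuration of 9); product used at once
Reagents that add atoms: none
Why: Proposed new method: the chiral primary amine condenses with the α-branched enal to an iminium ion, the chiral phosphate counter-anion hydrogen-bonds the ketol OH and guides its 6-exo-trig attack on one face of the β-carbon (oxane C2 becomes R), and the phosphoric acid so formed hands the proton back within the ion pair to the same face of the enamine α-carbon before hydrolysis, a net syn-hydroalkoxylation of the E-alkene that gives the anti (2R,2′R) aldehyde; the closest known reactions are primary-amine iminium catalysis of α-branched enals with sulfur and carbon nucleophiles followed by enamine protonation, and amine-catalysed intramolecular oxa-Michael additions to α-unbranched enals.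

**Step 6**
Reactants: 9 (2R)-6-methyl-2-[(2R)-5-oxooxan-2-yl]hept-5-enal
Product: 10 (6R)-6-[(1S,2S,3R)-2-hydroxy-3-(prop-1-en-2-yl)cyclopentyl]oxan-3-one
Conditions: Me2AlCl (2.5 equiv), CH2Cl2, −78 °C
Reagents that add atoms: none
Why: Me2AlCl-promoted intramolecular carbonyl-ene reaction through the concerted cis-fused bicyclic transition state puts OH and isopropenyl cis, while the oxanyl group on the existing α-stereocentre sits on the convex face, trans to both; this sets the carbinol carbon (S) and the isopropenyl carbon (R).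

**Step 7**
Reactants: 9 (2R)-6-methyl-2-[(2R)-5-oxooxan-2-yl]hept-5-enal
Product: 11 (6R)-6-[(1S,2S,3S)-2-hydroxy-3-(prop-1-en-2-yl)cyclopentyl]oxan-3-one
Conditions: confined binaphthol-derived imidodiphosphoric acid (5 mol %, enantiomer matched to 9), cyclohexane, rt
Reagents that add atoms: none
Why: Confined Brønsted-acid-catalysed carbonyl-ene cyclisation, which runs stepwise (Prins-type) and is known to give trans-2-alkenyl cyclopentanols, should deliver the all-trans ring (OH trans to isopropenyl and to the oxanyl group), setting the carbinol carbon (S) and the isopropenyl carbon (S).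

**Step 8**
Reactants: 10 (6R)-6-[(1S,2S,3R)-2-hydroxy-3-(prop-1-en-2-yl)cyclopentyl]oxan-3-one; 12 butane-1,4-diylbis(triphenylphosphonium) dibromide
Product: 14 [(4Z)-4-{(6R)-6-[(1S,2S,3R)-2-hydroxy-3-(prop-1-en-2-yl)cyclopentyl]oxan-3-ylidene}butyl]triphenylphosphonium bromide, via monoylide 13 (not isolated)
Conditions: 12 (4 equiv), KN(SiMe3)2 (2 equiv), THF, 0 °C; then 10, −78 °C to rt
Reagents that add atoms: none
Why: Wittig olefination with the monoylide of the C4 bis-phosphonium salt; unstabilised ylides add to α-alkoxy ketones with Still-type selectivity that places the new chain cis to the O–CH2 carbon (Z), and excess 12 with substoichiometric base keeps the second phosphonium end intact.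

**Step 9**
Reactants: 14 [(4Z)-4-{(6R)-6-[(1S,2S,3R)-2-hydroxy-3-(prop-1-en-2-yl)cyclopentyl]oxan-3-ylidene}butyl]triphenylphosphonium bromide; 11 (6R)-6-[(1S,2S,3S)-2-hydroxy-3-(prop-1-en-2-yl)cyclopentyl]oxan-3-one
Product: 16 (1S,2S,5R)-2-[(2R,5Z)-5-[(4Z)-4-{(6R)-6-[(1S,2S,3S)-2-hydroxy-3-(prop-1-en-2-yl)cyclopentyl]oxan-3-ylidene}butylidene]oxan-2-yl]-5-(prop-1-en-2-yl)cyclopentan-1-ol, via ylide 15 (not isolated)
Conditions: KN(SiMe3)2 (1.1 equiv), THF, −78 °C; then 11 (1.2 equiv), −78 °C to rt
Reagents that add atoms: none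
Why: A second Still-type Z-selective Wittig olefination, now of ylide 15 with α-alkoxy ketone 11, forms the other exocyclic alkene and joins the two different halves without touching any stereocentre.

**Compound list**
1 | 1-bromo-3-methylbut-2-ene (prenyl bromide) | CC(C)=CCBr | starting material
2 | [2-(1,3-dioxolan-2-yl)ethyl]magnesium bromide | Br[Mg]CCC1OCCO1 | starting material
3 | 2-(5-methylhex-4-en-1-yl)-1,3-dioxolane | CC(C)=CCCCC1OCCO1 | intermediate (not isolated)
4 | 6-methylhept-5-enal | CC(C)=CCCCC=O | intermediate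
5 | furan-2-ylmethanol (furfuryl alcohol) | OCc1ccco1 | starting material
6 | 6-hydroxy-2H-pyran-3(6H)-one (racemic lactol) | O=C1COC(O)C=C1 | intermediate
7 | 6-hydroxyoxan-3-one (racemic lactol of 5-hydroxy-4-oxopentanal) | O=C1CCC(O)OC1 | intermediate
8 | (2E)-7-hydroxy-2-(4-methylpent-3-en-1-yl)-6-oxohept-2-enal | O=C/C(CCC=C(C)C)=C/CCC(=O)CO | intermediate
9 | (2R)-6-methyl-2-[(2R)-5-oxooxan-2-yl]hept-5-enal | O=C[C@H](CCC=C(C)C)[C@H]1CCC(=O)CO1 | intermediate
10 | (6R)-6-[(1S,2S,3R)-2-hydroxy-3-(prop-1-en-2-yl)cyclopentyl]oxan-3-one (cis half) | C=C(C)[C@H]1CC[C@H]([C@H]2CCC(=O)CO2)[C@H]1O | intermediate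
11 | (6R)-6-[(1S,2S,3S)-2-hydroxy-3-(prop-1-en-2-yl)cyclopentyl]oxan-3-one (trans half) | C=C(C)[C@@H]1CC[C@H]([C@H]2CCC(=O)CO2)[C@H]1O | intermediate
12 | butane-1,4-diylbis(triphenylphosphonium) dibromide | [Br-].[Br-].c1ccc(cc1)[P+](CCCC[P+](c1ccccc1)(c1ccccc1)c1ccccc1)(c1ccccc1)c1ccccc1 | starting material
13 | triphenyl[4-(triphenyl-λ5-phosphanylidene)butyl]phosphonium bromide (monoylide) | [Br-].C(CCC[P+](c1ccccc1)(c1ccccc1)c1ccccc1)=P(c1ccccc1)(c1ccccc1)c1ccccc1 | intermediate (not isolated)
14 | [(4Z)-4-{(6R)-6-[(1S,2S,3R)-2-hydroxy-3-(prop-1-en-2-yl)cyclopentyl]oxan-3-ylidene}butyl]triphenylphosphonium bromide | C=C(C)[C@H]1CC[C@H]([C@H]2CC/C(=C/CCC[P+](c3ccccc3)(c3ccccc3)c3ccccc3)CO2)[C@H]1O.[Br-] | intermediate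
15 | ylide of 14: (1S,2S,5R)-5-(prop-1-en-2-yl)-2-[(2R,5Z)-5-[4-(triphenyl-λ5-phosphanylidene)butylidene]oxan-2-yl]cyclopentan-1-ol | C=C(C)[C@H]1CC[C@H]([C@H]2CC/C(=C/CCC=P(c3ccccc3)(c3ccccc3)c3ccccc3)CO2)[C@H]1O | intermediate (not isolated)
16 | CNP0267443.2: (1S,2S,5R)-2-[(2R,5Z)-5-[(4Z)-4-{(6R)-6-[(1S,2S,3S)-2-hydroxy-3-(prop-1-en-2-yl)cyclopentyl]oxan-3-ylidene}butylidene]oxan-2-yl]-5-(prop-1-en-2-yl)cyclopentan-1-ol | C=C(C)[C@H]1CC[C@H]([C@H]2CC/C(=C/CC/C=C3/CC[C@H]([C@H]4CC[C@@H](C(=C)C)[C@@H]4O)OC3)CO2)[C@H]1O | target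

**Step count and risks**
Total steps: 9. Longest linear sequence: 7 (5 → 6 → 7 → 8 → 9 → 10 → 14 → 16).

Three steps most likely to fail:

Step 4 (cross-aldol condensation). Self-condensation of 4 or intramolecular aldol of the open ketoaldehyde form of 7 may dominate. The fallback sets out from 4 and comes back at 8, replacing the catalytic condensation by a stoichiometric stabilised-ylide olefination. Organocatalytic α-bromination of 4 (4,4-dibromo-2,6-di-tert-butylcyclohexa-2,5-dienone, cat. pyrrolidine/PhCO2H) gives 2-bromo-6-methylhept-5-enal F1. PPh3 in toluene converts it to (1-formyl-5-methylhex-4-en-1-yl)triphenylphosphonium bromide F2, and aqueous NaOH gives the formyl-stabilised ylide 6-methyl-2-(triphenyl-λ5-phosphanylidene)hept-5-enal F3. Heating F3 with lactol 7 in toluene at 90 °C olefinates only the aldehyde of the open form, E-selectively, to give 8.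

Step 5 (the new oxa-Michael/protonation). The primary amine may be tied up by the ketol (imine or Heyns-type chemistry), the protonation may give poor anti/syn control, or 9 may epimerise under the catalyst. The fallback sets out from 7 (with 4) and comes back at 9, using a C–C bond to set the stereodiad and a plain etherification to close the ring. D-Proline-catalysed direct cross-aldol (DMF, 4 °C, slow addition of 4) gives the anti aldol (2R,3R)-3,7-dihydroxy-2-(4-methylpent-3-en-1-yl)-6-oxoheptanal F4. Selective sulfonylation of the primary ketol hydroxyl (TsCl, pyridine, 0 °C) gives (5R,6R)-6-formyl-5-hydroxy-10-methyl-2-oxoundec-9-en-1-yl 4-methylbenzenesulfonate F5. Ag2O in CH2Cl2 then closes the oxane by 6-exo-tet Williamson etherification to 9.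

Step 8 (first Wittig). Mono-olefination with the bis-salt is partly statistical (double olefination to the symmetric dimer), salt 14 is hard to purify, and the Z-preference of a cyclic α-alkoxy ketone is not proven. The fallback sets out from 10 and comes back at 14, using a linchpin with two different ends. Wittig reaction of 10 with the ylide of commercial (4-hydroxybutyl)triphenylphosphonium bromide (2 equiv KN(SiMe3)2, THF) gives the neutral alcohol (4Z)-4-{(6R)-6-[(1S,2S,3R)-2-hydroxy-3-(prop-1-en-2-yl)cyclopentyl]oxan-3-ylidene}butan-1-ol F6, whose Z and E isomers can be separated on silica. Appel bromination of the primary hydroxyl (CBr4, PPh3, 0 °C) gives (1S,2S,5R)-2-[(2R,5Z)-5-(4-bromobutylidene)oxan-2-yl]-5-(prop-1-en-2-yl)cyclopentan-1-ol F7, and PPh3 in refluxing MeCN gives 14.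

**Further compounds**
F1 | step 4 | 2-bromo-6-methylhept-5-enal | CC(C)=CCCC(Br)C=O
F2 | step 4 | (1-formyl-5-methylhex-4-en-1-yl)triphenylphosphonium bromide | CC(C)=CCCC(C=O)[P+](c1ccccc1)(c1ccccc1)c1ccccc1.[Br-]
F3 | step 4 | 6-methyl-2-(triphenyl-λ5-phosphanylidene)hept-5-enal | CC(C)=CCCC(C=O)=P(c1ccccc1)(c1ccccc1)c1ccccc1
F4 | step 5 | (2R,3R)-3,7-dihydroxy-2-(4-methylpent-3-en-1-yl)-6-oxoheptanal | O=C[C@H](CCC=C(C)C)[C@H](O)CCC(=O)CO
F5 | step 5 | (5R,6R)-6-formyl-5-hydroxy-10-methyl-2-oxoundec-9-en-1-yl 4-methylbenzenesulfonate | O=C[C@H](CCC=C(C)C)[C@H](O)CCC(=O)COS(=O)(=O)c1ccc(C)cc1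
F6 | step 8 | (4Z)-4-{(6R)-6-[(1S,2S,3R)-2-hydroxy-3-(prop-1-en-2-yl)cyclopentyl]oxan-3-ylidene}butan-1-ol | C=C(C)[C@H]1CC[C@H]([C@H]2CC/C(=C/CCCO)CO2)[C@H]1O
F7 | step 8 | (1S,2S,5R)-2-[(2R,5Z)-5-(4-bromobutylidene)oxan-2-yl]-5-(prop-1-en-2-yl)cyclopentan-1-ol | C=C(C)[C@H]1CC[C@H]([C@H]2CC/C(=C/CCCBr)CO2)[C@H]1O
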